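**Retrosynthetic overview**

1. Numbering: C1 = ArCH2, C2–C7 = carbocycle (C6–Br, C7 quaternary), C8–C15 = chain (C10/C11 epoxide, C14–Br, C15–O). The 16-membered ring is formed last, at C1–C2, by an intramolecular benzylzinc/enol-triflate (Negishi) coupling that also creates the tetrasubstituted alkene; the phenol silyl ether is removed at the end.
2. Epoxide: Shi epoxidation of the acyclic E-C10=C11 alkene, which is made by B-alkyl Suzuki coupling at C9–C10 while C2/C3 is still a deactivated enol triflate.
3. Tertiary bromo ester: the (R)-bromohydrin (Shi epoxide opened by bromide at C14) is acylated with chloromethylated, silylated 4-hydroxybenzoic acid.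
4. C6–Br/C7 pair: bromonium-induced semipinacol rearrangement (1,2-vinyl shift) of a tertiary allylic alcohol; the carbocycle is present from the start.
5. Key step: enantioselective deprotonation of meso cis-2,6-dimethylcyclohexanone (symmetry breaking). Its single stereocentre is relayed through vinyl addition and the semipinacol shift into C6 and C7, then erased at the enol triflate. Ring order: carbocycle (given) → oxiranes → macrocycle.

Assumption: the (R,R)-amide is taken to give the (R)-enol silane and vinyl is taken to add trans to the C6 methyl; if the net sense is the opposite, the antipodal amide is used and nothing else changes.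

**Route**

Step 1
Reactants: 1 cis-2,6-dimethylcyclohexan-1-one (meso, pure cis isomer)
Product: 3 (R)-[(2,6-dimethylcyclohex-1-en-1-yl)oxy]trimethylsilane, via lithium enolate 2 (not isolated)
Conditions: (R,R)-bis(1-phenylethyl)amine, n-BuLi, THF, −78 °C; TMSCl (in situ quench); 1 added slowly, −78 °C
Reagents that add atoms: chlorotrimethylsilane, C[Si](C)(C)Cl
Why: Enantioselective deprotonation of a meso ketone by a chiral lithium amide (Simpkins–Koga desymmetrisation) removes one of the two enantiotopic α-hydrogens, and the TMSCl quench fixes the enolate, leaving C6 as a single (R) stereocentre (about 90% ee expected) that is the only source of absolute configuration for the carbocycle.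

Step 2
Reactants: 3 (R)-[(2,6-dimethylcyclohex-1-en-1-yl)oxy]trimethylsilane
Product: 4 (R)-2,6-dimethylcyclohex-2-en-1-one
Conditions: Pd(OAc)2 (10 mol %), O2 (1 atm), DMSO, 25 °C
Reagents that add atoms: none
Why: Saegusa–Ito dehydrogenation (aerobic variant): the Pd enolate at C2 undergoes β-hydride elimination into the ring under neutral conditions, so the α′ stereocentre at C6 is not touched.

Step 3
Reactants: 4 (R)-2,6-dimethylcyclohex-2-en-1-one
Product: 5 (1R,6R)-1-ethenyl-2,6-dimethylcyclohex-2-en-1-ol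
Conditions: CH2=CHMgBr, THF, −78 °C; aq. NH4Cl
Reagents that add atoms: vinylmagnesium bromide, C=C[Mg]Br
Why: Grignard 1,2-addition to the enone carbonyl, with vinyl entering from the face away from the adjacent C6 methyl (equatorial attack on the half-chair), gives the 1R carbinol with OH cis to that methyl (dr about 5–8:1 expected, minor isomer removed by chromatography).

Step 4
Reactants: 5 (1R,6R)-1-ethenyl-2,6-dimethylcyclohex-2-en-1-ol
Product: 6 (2S,3S,6R)-3-bromo-2-ethenyl-2,6-dimethylcyclohexan-1-one
Conditions: NBS, NaHCO3, CH2Cl2, −40 → 0 °C, dark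
Reagents that add atoms: N-bromosuccinimide, O=C1CCC(=O)N1Br
Why: Proposed new method: bromonium-induced semipinacol rearrangement, in which Br+ adds to the trisubstituted ring alkene (more electron-rich than the vinyl group) and the vinyl group on the opposite face migrates from the carbinol carbon to the tertiary cationic carbon as the C=O forms, so the carbinol configuration is transferred to the new quaternary centre (2S) and the C–Br centre (3S) is set trans to the migrated vinyl by anti addition; the closest known chemistry is the NBS-induced semipinacol rearrangement of tertiary allylic alcohols to α-quaternary β-bromo ketones.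

Step 5
Reactants: 6 (2S,3S,6R)-3-bromo-2-ethenyl-2,6-dimethylcyclohexan-1-one
Product: 8 (5S,6S)-5-bromo-6-ethenyl-2,6-dimethylcyclohex-1-en-1-yl trifluoromethanesulfonate, via potassium enolate 7 (not isolated)
Conditions: KHMDS, THF, −78 °C; PhNTf2, −78 → 0 °C
Reagents that add atoms: N-phenylbis(trifluoromethanesulfonimide), O=S(=O)(N(c1ccccc1)S(=O)(=O)C(F)(F)F)C(F)(F)F
Why: Enol triflate formation: C6 is the only enolisable position, so one tetrasubstituted enolate forms and is O-triflated, which erases the relay stereocentre and leaves the C–Br and quaternary centres untouched.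

Step 6
Reactants: 9 6-methylhept-5-en-2-one
Product: 13 6-methylhept-5-en-1-yne, via lithium enolate 10 (not isolated), via enol phosphate 11 (not isolated), via lithium acetylide 12 (not isolated)
Conditions: LDA, THF, −78 °C; ClP(O)(OEt)2; LDA (2.3 equiv), −78 °C → rt; aq. NH4Cl
Reagents that add atoms: none
Why: Negishi methyl-ketone-to-alkyne protocol: O-phosphorylation of the kinetic enolate, then LDA-induced β-elimination of diethyl phosphate from the terminal enol phosphate; no stereocentre is involved.

Step 7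
Reactants: 13 6-methylhept-5-en-1-yne
Product: 15 (E)-1-iodo-2,6-dimethylhepta-1,5-diene, via alkenylalane 14 (not isolated)
Conditions: Me3Al, Cp2ZrCl2 (cat.), CH2Cl2, 0 °C → rt; I2, THF, −30 °C
Reagents that add atoms: trimethylaluminium, C[Al](C)C; iodine, II
Why: Zr-catalysed Negishi carboalumination adds Me–Al syn across the terminal alkyne (methyl to the internal carbon) and iodinolysis of the C–Al bond proceeds with retention, giving the E iodoalkene while the remote trisubstituted alkene stays inert.

Step 8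
Reactants: 15 (E)-1-iodo-2,6-dimethylhepta-1,5-diene
Product: 16 (S)-3-[(E)-5-iodo-4-methylpent-4-en-1-yl]-2,2-dimethyloxirane
Conditions: ent-Shi ketone (L-fructose-derived, 30 mol %), Oxone, K2CO3, Bu4NHSO4, MeCN–DMM–aq. buffer (pH 10.5), 0 °C
Reagents that add atoms: potassium peroxymonosulfate (Oxone), [K+].[O-]S(=O)(=O)OO
Why: Shi asymmetric epoxidation: the chiral dioxirane attacks only the electron-rich prenyl-type alkene (the iodoalkene is deactivated) through the spiro transition state and gives the S epoxide (about 90% ee expected).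

Step 9
Reactants: 16 (S)-3-[(E)-5-iodo-4-methylpent-4-en-1-yl]-2,2-dimethyloxirane
Product: 17 (R,E)-3-bromo-7-iodo-2,6-dimethylhept-6-en-2-ol
Conditions: Li2NiBr4, THF, 0 °C → rt; pH 7 buffer
Reagents that add atoms: dilithium tetrabromonickelate, [Li+].[Li+].[Ni+2].[Br-].[Br-].[Br-].[Br-]
Why: Regioselective SN2 epoxide opening by soft bromide at the secondary carbon under non-acidic conditions proceeds with inversion and gives the R secondary bromide next to the free tertiary alcohol.

Step 10
Reactants: 18 4-hydroxybenzoic acid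
Product: 20 3-(chloromethyl)-4-hydroxybenzoic acid, via hydroxymethyl acid 19 (not isolated)
Conditions: (CH2O)n, conc. HCl, HCl (g), 45 °C
Reagents that add atoms: formaldehyde (as paraformaldehyde), C=O; hydrogen chloride, Cl
Why: Blanc chloromethylation (electrophilic aromatic substitution): the phenol OH directs the hydroxymethyl cation ortho (para is blocked by CO2H) and HCl converts the benzylic alcohol into the chloride; no stereocentre.

Step 11
Reactants: 20 3-(chloromethyl)-4-hydroxybenzoic acid
Product: 22 3-(chloromethyl)-4-[(triisopropylsilyl)oxy]benzoic acid, via bis-silyl compound 21 (not isolated)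
Conditions: TIPSOTf (2.2 equiv), 2,6-lutidine, CH2Cl2, −78 → 0 °C; then THF/1 M HCl, rt
Reagents that add atoms: triisopropylsilyl trifluoromethanesulfonate, CC(C)[Si](OS(=O)(=O)C(F)(F)F)(C(C)C)C(C)C
Why: Silylation of phenol and acid with a silyl triflate and the non-nucleophilic base 2,6-lutidine (which does not attack the benzylic chloride), followed by selective hydrolysis of the labile silyl ester; no stereocentre.

Step 12
Reactants: 22 3-(chloromethyl)-4-[(triisopropylsilyl)oxy]benzoic acid; 17 (R,E)-3-bromo-7-iodo-2,6-dimethylhept-6-en-2-ol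
Product: 24 (3R,6E)-3-bromo-7-iodo-2,6-dimethylhept-6-en-2-yl 3-(chloromethyl)-4-[(triisopropylsilyl)oxy]benzoate, via symmetric anhydride 23 (not isolated)
Conditions: 22 (2.4 equiv), DCC (1.2 equiv), CH2Cl2, 0 °C → rt, filter; then 17, Sc(OTf)3 (5 mol %), MeCN, −20 → 0 °C
Reagents that add atoms: none
Why: Sc(OTf)3-catalysed acylation of a hindered tertiary alcohol by a symmetric aroyl anhydride (Yamamoto acylation) avoids nucleophilic amines that would quaternise the benzylic chloride and alkoxide bases that would close the bromohydrin to an epoxide, and the C3 stereocentre is not involved.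

Step 13
Reactants: 8 (5S,6S)-5-bromo-6-ethenyl-2,6-dimethylcyclohex-1-en-1-yl trifluoromethanesulfonate; 24 (3R,6E)-3-bromo-7-iodo-2,6-dimethylhept-6-en-2-yl 3-(chloromethyl)-4-[(triisopropylsilyl)oxy]benzoate
Product: 26 (3R,6E)-3-bromo-9-[(1S,6S)-6-bromo-1,3-dimethyl-2-(triflyloxy)cyclohex-2-en-1-yl]-2,6-dimethylnon-6-en-2-yl 3-(chloromethyl)-4-[(triisopropylsilyl)oxy]benzoate, via alkylborane 25 (not isolated)
Conditions: 8, 9-BBN, THF, rt; then 24, Pd(dppf)Cl2 (5 mol %), AsPh3, aq. K3PO4, THF, rt
Reagents that add atoms: none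
Why: B-alkyl Suzuki–Miyaura coupling: 9-BBN hydroborates only the monosubstituted vinyl group, and Pd(0) inserts into the alkenyl iodide much faster than into the hindered enol triflate, the benzylic chloride or the alkyl bromides, so the E geometry is retained and no stereocentre is formed (minor enantiomers of 8 and 24 become separable diastereomers here).

Step 14
Reactants: 26 (3R,6E)-3-bromo-9-[(1S,6S)-6-bromo-1,3-dimethyl-2-(triflyloxy)cyclohex-2-en-1-yl]-2,6-dimethylnon-6-en-2-yl 3-(chloromethyl)-4-[(triisopropylsilyl)oxy]benzoate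
Product: 27 (R)-3-bromo-5-[(2S,3S)-3-{2-[(1S,6S)-6-bromo-1,3-dimethyl-2-(triflyloxy)cyclohex-2-en-1-yl]ethyl}-2-methyloxiran-2-yl]-2-methylpentan-2-yl 3-(chloromethyl)-4-[(triisopropylsilyl)oxy]benzoate
Conditions: ent-Shi ketone (30 mol %), Oxone, K2CO3, Bu4NHSO4, MeCN–DMM–aq. buffer (pH 10.5), 0 °C
Reagents that add atoms: potassium peroxymonosulfate (Oxone), [K+].[O-]S(=O)(=O)OO
Why: Shi asymmetric epoxidation of the only electron-rich alkene (the enol triflate alkene is deactivated) on an acyclic E-trisubstituted olefin, so the catalyst sets both epoxide centres (2S,3S) before the tetrasubstituted ring alkene exists.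

Step 15
Reactants: 27 (R)-3-bromo-5-[(2S,3S)-3-{2-[(1S,6S)-6-bromo-1,3-dimethyl-2-(triflyloxy)cyclohex-2-en-1-yl]ethyl}-2-methyloxiran-2-yl]-2-methylpentan-2-yl 3-(chloromethyl)-4-[(triisopropylsilyl)oxy]benzoate
Product: 29 O-triisopropylsilyl ether of the target macrolide, via benzylzinc chloride 28 (not isolated)
Conditions: Zn dust, LiCl, THF, 25 °C; then syringe-pump addition to Pd2(dba)3 (5 mol %), SPhos (12 mol %), THF, 60 °C (final 1 mM)
Reagents that add atoms: none
Why: Intramolecular Negishi sp3–sp2 coupling: zinc inserts selectively into the benzylic C–Cl bond and Pd/SPhos couples the benzylzinc with the hindered cyclohexenyl triflate under high dilution, closing the 16-membered ring and creating the tetrasubstituted alkene without touching any stereocentre.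

Step 16
Reactants: 29 O-triisopropylsilyl ether of the target macrolide
Product: 30 CNP0420597.1 (6S,7S,10S,11S,14R in the numbering above)
Conditions: TBAF, AcOH, THF, 0 °C
Reagents that add atoms: none
Why: Fluoride cleavage of the aryl silyl ether buffered with acetic acid (desilylation) is near-neutral and leaves the epoxide, the tertiary ester and both secondary bromides intact.

**Compound list**

1 | cis-2,6-dimethylcyclohexan-1-one (meso) | C[C@@H]1CCC[C@H](C)C1=O | starting material
2 | lithium (R)-2,6-dimethylcyclohex-1-en-1-olate | C[C@@H]1CCCC(C)=C1O[Li] | intermediate (not isolated)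
3 | (R)-[(2,6-dimethylcyclohex-1-en-1-yl)oxy]trimethylsilane | C[C@@H]1CCCC(C)=C1O[Si](C)(C)C | intermediate
4 | (R)-2,6-dimethylcyclohex-2-en-1-one | C[C@@H]1CCC=C(C)C1=O | intermediate
5 | (1R,6R)-1-ethenyl-2,6-dimethylcyclohex-2-en-1-ol | C[C@@H]1CCC=C(C)[C@@]1(O)C=C | intermediate
6 | (2S,3S,6R)-3-bromo-2-ethenyl-2,6-dimethylcyclohexan-1-one (C6 configuration is of no consequence) | C[C@@H]1CC[C@H](Br)[C@@](C)(C=C)C1=O | intermediate
7 | potassium (5S,6S)-5-bromo-6-ethenyl-2,6-dimethylcyclohex-1-en-1-olate | CC1=C(O[K])[C@](C)(C=C)[C@@H](Br)CC1 | intermediate (not isolated)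
8 | (5S,6S)-5-bromo-6-ethenyl-2,6-dimethylcyclohex-1-en-1-yl trifluoromethanesulfonate | CC1=C(OS(=O)(=O)C(F)(F)F)[C@](C)(C=C)[C@@H](Br)CC1 | intermediate
9 | 6-methylhept-5-en-2-one | CC(=O)CCC=C(C)C | starting material
10 | lithium 6-methylhepta-1,5-dien-2-olate | [Li]OC(=C)CCC=C(C)C | intermediate (not isolated)
11 | diethyl 6-methylhepta-1,5-dien-2-yl phosphate | C=C(CCC=C(C)C)OP(=O)(OCC)OCC | intermediate (not isolated)
12 | lithium 6-methylhept-5-en-1-yn-1-ide | [Li]C#CCCC=C(C)C | intermediate (not isolated)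
13 | 6-methylhept-5-en-1-yne | C#CCCC=C(C)C | intermediate
14 | (E)-(2,6-dimethylhepta-1,5-dien-1-yl)dimethylalane | C[Al](C)/C=C(C)/CCC=C(C)C | intermediate (not isolated)
15 | (E)-1-iodo-2,6-dimethylhepta-1,5-diene | I/C=C(C)/CCC=C(C)C | intermediate
16 | (S)-3-[(E)-5-iodo-4-methylpent-4-en-1-yl]-2,2-dimethyloxirane | I/C=C(C)/CC[C@@H]1OC1(C)C | intermediate
17 | (R,E)-3-bromo-7-iodo-2,6-dimethylhept-6-en-2-ol | I/C=C(C)/CC[C@@H](Br)C(C)(C)O | intermediate
18 | 4-hydroxybenzoic acid | OC(=O)c1ccc(O)cc1 | starting material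
19 | 4-hydroxy-3-(hydroxymethyl)benzoic acid | OCc1cc(ccc1O)C(O)=O | intermediate (not isolated)
20 | 3-(chloromethyl)-4-hydroxybenzoic acid | ClCc1cc(ccc1O)C(O)=O | intermediate
21 | triisopropylsilyl 3-(chloromethyl)-4-[(triisopropylsilyl)oxy]benzoate | ClCc1cc(ccc1O[Si](C(C)C)(C(C)C)C(C)C)C(=O)O[Si](C(C)C)(C(C)C)C(C)C | intermediate (not isolated)
22 | 3-(chloromethyl)-4-[(triisopropylsilyl)oxy]benzoic acid | ClCc1cc(ccc1O[Si](C(C)C)(C(C)C)C(C)C)C(O)=O | intermediate
23 | 3-(chloromethyl)-4-[(triisopropylsilyl)oxy]benzoic anhydride | ClCc1cc(ccc1O[Si](C(C)C)(C(C)C)C(C)C)C(=O)OC(=O)c1ccc(O[Si](C(C)C)(C(C)C)C(C)C)c(CCl)c1 | intermediate (not isolated)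
24 | (3R,6E)-3-bromo-7-iodo-2,6-dimethylhept-6-en-2-yl 3-(chloromethyl)-4-[(triisopropylsilyl)oxy]benzoate | I/C=C(C)/CC[C@@H](Br)C(C)(C)OC(=O)c1ccc(O[Si](C(C)C)(C(C)C)C(C)C)c(CCl)c1 | intermediate
25 | (5S,6S)-6-[2-(9-borabicyclo[3.3.1]nonan-9-yl)ethyl]-5-bromo-2,6-dimethylcyclohex-1-en-1-yl trifluoromethanesulfonate | CC1=C(OS(=O)(=O)C(F)(F)F)[C@](C)(CCB2C3CCCC2CCC3)[C@@H](Br)CC1 | intermediate (not isolated)
26 | (3R,6E)-3-bromo-9-[(1S,6S)-6-bromo-1,3-dimethyl-2-(triflyloxy)cyclohex-2-en-1-yl]-2,6-dimethylnon-6-en-2-yl 3-(chloromethyl)-4-[(triisopropylsilyl)oxy]benzoate | CC1=C(OS(=O)(=O)C(F)(F)F)[C@](C)(CC/C=C(C)/CC[C@@H](Br)C(C)(C)OC(=O)c2ccc(O[Si](C(C)C)(C(C)C)C(C)C)c(CCl)c2)[C@@H](Br)CC1 | intermediate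
27 | (R)-3-bromo-5-[(2S,3S)-3-{2-[(1S,6S)-6-bromo-1,3-dimethyl-2-(triflyloxy)cyclohex-2-en-1-yl]ethyl}-2-methyloxiran-2-yl]-2-methylpentan-2-yl 3-(chloromethyl)-4-[(triisopropylsilyl)oxy]benzoate | CC1=C(OS(=O)(=O)C(F)(F)F)[C@](C)(CC[C@@H]2O[C@@]2(C)CC[C@@H](Br)C(C)(C)OC(=O)c2ccc(O[Si](C(C)C)(C(C)C)C(C)C)c(CCl)c2)[C@@H](Br)CC1 | intermediate
28 | benzylzinc chloride derived from 27 (ArCH2ZnCl) | CC1=C(OS(=O)(=O)C(F)(F)F)[C@](C)(CC[C@@H]2O[C@@]2(C)CC[C@@H](Br)C(C)(C)OC(=O)c2ccc(O[Si](C(C)C)(C(C)C)C(C)C)c(C[Zn]Cl)c2)[C@@H](Br)CC1 | intermediate (not isolated)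
29 | O-triisopropylsilyl ether of the target macrolide | CC1=C2Cc3cc(ccc3O[Si](C(C)C)(C(C)C)C(C)C)C(=O)OC(C)(C)[C@H](Br)CC[C@]3(C)O[C@H]3CC[C@]2(C)[C@@H](Br)CC1 | intermediate
30 | CNP0420597.1 (6S,7S,10S,11S,14R) | CC1=C2Cc3cc(ccc3O)C(=O)OC(C)(C)[C@H](Br)CC[C@]3(C)O[C@H]3CC[C@]2(C)[C@@H](Br)CC1 | target

**Step count and risks**

Total step count: 16. Longest linear sequence: 9 steps (steps 1–5, then 13–16; the chain line 6–9, 12, 13–16 is equally long).

Step 4 (bromonium semipinacol). Possible failures are closure to a bromo-epoxide, ionisation of the tertiary allylic alcohol, or attack on the vinyl group. The fallback sets out from 5. The alcohol is capped as the trimethylsilyl ether F1 (TMSOTf, 2,6-lutidine, CH2Cl2, −78 °C). The shift is then triggered with bromodiethylsulfonium bromopentachloroantimonate in MeNO2 at −25 °C, so that a silyl group and not a proton is lost (silyl-terminated semipinacol, no free OH to close an epoxide). This gives the same bromo ketone and comes back to the route at 6.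

Step 12 (acylation of the tertiary β-bromo alcohol without nucleophilic catalysis). The Lewis-acid acylation may be too slow or may ionise the alcohol. The fallback sets out from 17 and uses commercial 3-formyl-4-hydroxybenzoic acid, silylated (TIPSCl, imidazole, mild aqueous work-up) to 3-formyl-4-[(triisopropylsilyl)oxy]benzoic acid F2. With no benzylic halide present, the alcohol can be acylated under forcing DMAP catalysis (2,4,6-trichlorobenzoyl chloride, Et3N, then 17, DMAP, toluene, 60 °C) to the formyl ester F3. NaBH4 (THF/MeOH, −20 °C) gives the hydroxymethyl ester F4, and Ph3P/N-chlorosuccinimide (CH2Cl2, 0 °C) converts it into the benzylic chloride, which comes back to the route at 24.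

Step 15 (macrocyclic Negishi coupling onto a hindered tetrasubstituted enol triflate). Transmetalation may be too slow at high dilution, or the zinc salts may open the epoxide. The fallback sets out from 27. Oxidation of the benzylic chloride with N-methylmorpholine N-oxide (MeCN, 40 °C) gives the aldehyde F5. An intramolecular Nozaki–Hiyama–Kishi reaction (CrCl2, cat. NiCl2, DMF/THF, high dilution, rt) of the enol triflate onto the aldehyde closes the ring as the macrocyclic benzylic alcohol F6 (both C1 epimers are usable). Acetylation (Ac2O, DMAP, pyridine) gives the acetate F7. TBAF followed by NaBH4 (THF/i-PrOH, 0 °C) removes the silyl group; the phenoxide expels acetate to an ortho-quinone methide and hydride adds at C1. This comes back to the route at 30, without passing through 29.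

**Further compounds**

F1 | step 4 | [(1R,6R)-1-ethenyl-2,6-dimethylcyclohex-2-en-1-yl]oxy(trimethyl)silane | C[C@@H]1CCC=C(C)[C@@]1(O[Si](C)(C)C)C=C
F2 | step 12 | 3-formyl-4-[(triisopropylsilyl)oxy]benzoic acid | O=Cc1cc(ccc1O[Si](C(C)C)(C(C)C)C(C)C)C(O)=O
F3 | step 12 | (3R,6E)-3-bromo-7-iodo-2,6-dimethylhept-6-en-2-yl 3-formyl-4-[(triisopropylsilyl)oxy]benzoate | I/C=C(C)/CC[C@@H](Br)C(C)(C)OC(=O)c1ccc(O[Si](C(C)C)(C(C)C)C(C)C)c(C=O)c1
F4 | step 12 | (3R,6E)-3-bromo-7-iodo-2,6-dimethylhept-6-en-2-yl 3-(hydroxymethyl)-4-[(triisopropylsilyl)oxy]benzoate | I/C=C(C)/CC[C@@H](Br)C(C)(C)OC(=O)c1ccc(O[Si](C(C)C)(C(C)C)C(C)C)c(CO)c1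
F5 | step 15 | 3-formyl analogue of 27 (CHO in place of CH2Cl) | CC1=C(OS(=O)(=O)C(F)(F)F)[C@](C)(CC[C@@H]2O[C@@]2(C)CC[C@@H](Br)C(C)(C)OC(=O)c2ccc(O[Si](C(C)C)(C(C)C)C(C)C)c(C=O)c2)[C@@H](Br)CC1
F6 | step 15 | C1-hydroxy derivative of 29 (C1 epimers) | CC1=C2C(O)c3cc(ccc3O[Si](C(C)C)(C(C)C)C(C)C)C(=O)OC(C)(C)[C@H](Br)CC[C@]3(C)O[C@H]3CC[C@]2(C)[C@@H](Br)CC1
F7 | step 15 | C1-acetoxy derivative of 29 (C1 epimers) | CC1=C2C(OC(C)=O)c3cc(ccc3O[Si](C(C)C)(C(C)C)C(C)C)C(=O)OC(C)(C)[C@H](Br)CC[C@]3(C)O[C@H]3CC[C@]2(C)[C@@H](Br)CC1
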